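The route rests on disconnecting the C4–C4a bond of ring B. Ring A and the aryl substituent on C1 are the same 3,4-dioxygenated phenyl group, so C1 is a stereocentre only because one of the two is tied to C4. The precursor is therefore an open-chain 2-formylsuccinate (enol form) carrying a bis(3,4-dibenzyloxyphenyl)methyl group on the carbon that becomes C2, with that carbon already S. Under acid one of these rings adds to the formyl carbon and water is expelled, so ring B, the C3=C4 alkene and the C1 stereocentre are created in a single operation, with C1 dictated by C2. The malate ester is attached afterwards and all benzyl and tert-butyl groups are removed together.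

Key step: step 7

Assumption: the sense of induction in step 4 is assigned by analogy with simpler alkylidenesuccinate half-esters; should the (R,R) ligand deliver the 3S acid, the (S,S) ligand is used in the same way.

Remark: the ring atoms of all naphthalene compounds are numbered as in the target (C1 aryl-bearing carbon, C2 carboxyl-bearing carbon, C3=C4 alkene, ring A = C4a to C8a).

Step 1
Reactants: 1 3,4-bis(benzyloxy)benzaldehyde; 2 4-bromo-1,2-bis(benzyloxy)benzene
Product: 4 bis[3,4-bis(benzyloxy)phenyl]methanol, via arylmagnesium bromide 3 (not isolated)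
Conditions: 2, Mg, THF, 40 °C; then 1, 0 °C → rt; aq. NH4Cl
Reagents that add atoms: none
Why: Grignard addition of the arylmagnesium bromide to the aldehyde carbonyl, to which benzyl aryl ethers are inert; the carbinol carbon bears two identical aryl groups and is not stereogenic.

Step 2
Reactants: 4 bis[3,4-bis(benzyloxy)phenyl]methanol
Product: 5 bis[3,4-bis(benzyloxy)phenyl]methanone
Conditions: Dess–Martin periodinane, CH2Cl2, rt
Reagents that add atoms: none
Why: Dess–Martin oxidation of a secondary diaryl carbinol to the benzophenone is fast and near neutral, so the benzyl ethers and the electron-rich rings are left alone.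

Step 3
Reactants: 5 bis[3,4-bis(benzyloxy)phenyl]methanone; 6 dibenzyl succinate
Product: 8 3-(benzyloxycarbonyl)-4,4-bis[3,4-bis(benzyloxy)phenyl]but-3-enoic acid, via paraconic lactone 7 (not isolated)
Conditions: NaH, BnOH (cat.), THF–toluene, 60 °C; then aq. HCl
Reagents that add atoms: none
Why: Stobbe condensation, in which the succinate enolate adds to the ketone, the alkoxide lactonises onto the distal ester and base-induced E1cB opening of lactone 7 gives the alkylidene half-ester, so the ester on the alkene carbon stays benzyl and the CH2CO2H arm emerges free; benzyloxide as the only alkoxide present rules out ester scrambling.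

Step 4
Reactants: 8 3-(benzyloxycarbonyl)-4,4-bis[3,4-bis(benzyloxy)phenyl]but-3-enoic acid
Product: 9 (3R)-3-(benzyloxycarbonyl)-4,4-bis[3,4-bis(benzyloxy)phenyl]butanoic acid
Conditions: [Rh(cod)((R,R)-Et-DuPHOS)]BF4 (2 mol%), Et3N (10 mol%), H2 (10 bar), MeOH–THF, rt
Reagents that add atoms: none
Why: Asymmetric hydrogenation of a tetrasubstituted Stobbe-type itaconate half-ester with a cationic rhodium bisphospholane catalyst, in which the carboxylate chelates the metal and the ligand decides which alkene face receives H2, setting the R centre (future C2); the homogeneous catalyst does not hydrogenolyse benzyl ethers or esters.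

Step 5
Reactants: 9 (3R)-3-(benzyloxycarbonyl)-4,4-bis[3,4-bis(benzyloxy)phenyl]butanoic acid
Product: 10 4-allyl 1-benzyl (2R)-2-{bis[3,4-bis(benzyloxy)phenyl]methyl}butanedioate
Conditions: allyl bromide, KHCO3, DMF, rt
Reagents that add atoms: allyl bromide, C=CCBr
Why: SN2 O-alkylation of the potassium carboxylate; hydrogen carbonate is too weak a base to enolise the benzyl ester, so the stereocentre is untouched.

Step 6
Reactants: 10 4-allyl 1-benzyl (2R)-2-{bis[3,4-bis(benzyloxy)phenyl]methyl}butanedioate; 11 2,2,2-trifluoroethyl formate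
Product: 13 1-allyl 4-benzyl (2Z,3S)-3-{bis[3,4-bis(benzyloxy)phenyl]methyl}-2-(hydroxymethylidene)butanedioate (enol tautomer of the formyl diester), via lithium ester enolate 12 (not isolated)
Conditions: LiN(i-Pr)2 (1.05 equiv), THF, −78 °C; then 11, −78 °C; AcOH
Reagents that add atoms: none
Why: Crossed Claisen condensation (C-formylation), in which the amide base removes a proton kinetically from the unhindered CH2 next to the allyl ester and not from the CH flanked by the bis(aryl)methyl group, the activated formate acylates the enolate at −78 °C, and the product rests as its own enolate until the acidic quench, which shields the neighbouring stereocentre from epimerisation.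

Step 7
Reactants: 13 1-allyl 4-benzyl (2Z,3S)-3-{bis[3,4-bis(benzyloxy)phenyl]methyl}-2-(hydroxymethylidene)butanedioate
Product: 15 3-allyl 2-benzyl (1R,2S)-6,7-bis(benzyloxy)-1-[3,4-bis(benzyloxy)phenyl]-1,2-dihydronaphthalene-2,3-dicarboxylate, via tetralin-4-ol carbinol 14 (not isolated)
Conditions: TFA–CH2Cl2 (1:4), 0 °C, argon
Reagents that add atoms: none
Why: TFA converts the enol into the O-protonated C4 aldehyde, which is attacked by the ring carbon ortho to C1 and para to a benzyloxy group of one aryl ring (Friedel–Crafts hydroxyalkylation) to give carbinol 14; ionisation of this benzylic alcohol and loss of the C3 proton then give the C3=C4 bond conjugated with the allyl ester and ring A. The closest known reaction is the Bradsher-type cyclodehydration of α-formyl-γ-arylbutyrates to 3,4-dihydro-2-naphthoates. Ring B closes in a six-membered mode that is exo with respect to the C=O bond being broken (6-exo-trig), the arene being the nucleophile. C1 becomes a stereocentre in the C4–C4a bond-forming event and is controlled by the C2 centre: in the least crowded staggered conformer about C1–C2, with the two hydrogens anti, only one aryl ring lies gauche to C3 and can reach C4, and closure through it leaves the spectator ring trans to the C2 ester (1R,2S), which is also the more stable arrangement of the product. The step needs group selectivity between the diastereotopic aryl rings, which this relay from C2 should secure, site selectivity within the ring, secured by para activation and by crowding of the position between C1 and the ether oxygen, and retention at C2, secured by an acid medium in which the benzyl ester does not enolise. Benzyl ethers and both esters are expected to survive dilute TFA at 0 °C.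

Step 8
Reactants: 15 3-allyl 2-benzyl (1R,2S)-6,7-bis(benzyloxy)-1-[3,4-bis(benzyloxy)phenyl]-1,2-dihydronaphthalene-2,3-dicarboxylate
Product: 16 (1R,2S)-2-(benzyloxycarbonyl)-6,7-bis(benzyloxy)-1-[3,4-bis(benzyloxy)phenyl]-1,2-dihydronaphthalene-3-carboxylic acid
Conditions: Pd(PPh3)4 (5 mol%), N-methylaniline, THF, rt
Reagents that add atoms: none
Why: Tsuji–Trost deallylation, in which zerovalent palladium ionises the allyl ester to a π-allyl complex that the weakly basic N-methylaniline captures, leaving benzyl esters, benzyl ethers, the alkene and the C2 centre untouched.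

Step 9
Reactants: 16 (1R,2S)-2-(benzyloxycarbonyl)-6,7-bis(benzyloxy)-1-[3,4-bis(benzyloxy)phenyl]-1,2-dihydronaphthalene-3-carboxylic acid; 17 di-tert-butyl (2S)-2-hydroxybutanedioate (di-tert-butyl L-malate)
Product: 18 di-tert-butyl (2S)-2-({(1R,2S)-2-(benzyloxycarbonyl)-6,7-bis(benzyloxy)-1-[3,4-bis(benzyloxy)phenyl]-1,2-dihydronaphthalen-3-yl}carbonyloxy)butanedioate
Conditions: DIC, DMAP (cat.), CH2Cl2, 0 °C → rt
Reagents that add atoms: none
Why: Steglich esterification, in which the carbodiimide activates the C3 acid and DMAP passes the acyl group to the secondary hydroxyl of the malate, whose stereocentre takes no part in bond making and is retained.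

Step 10
Reactants: 18 di-tert-butyl (2S)-2-({(1R,2S)-2-(benzyloxycarbonyl)-6,7-bis(benzyloxy)-1-[3,4-bis(benzyloxy)phenyl]-1,2-dihydronaphthalen-3-yl}carbonyloxy)butanedioate
Product: 19 (2S)-2-({(1R,2S)-2-carboxy-6,7-dihydroxy-1-(3,4-dihydroxyphenyl)-1,2-dihydronaphthalen-3-yl}carbonyloxy)butanedioic acid
Conditions: BCl3 (15 equiv), pentamethylbenzene (20 equiv), CH2Cl2, −78 → 0 °C; then H2O
Reagents that add atoms: none
Why: Lewis acid dealkylation, in which BCl3 coordinates the ether and ester oxygens and releases benzyl cations, trapped by pentamethylbenzene, and tert-butyl cations, trapped by chloride, so four phenols and three carboxylic acids are freed at once without reducing the C3=C4 alkene or cleaving the malate ester linkage.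

Compound list
1 | 3,4-bis(benzyloxy)benzaldehyde | O=Cc1ccc(OCc2ccccc2)c(OCc2ccccc2)c1 | starting material
2 | 4-bromo-1,2-bis(benzyloxy)benzene | Brc1ccc(OCc2ccccc2)c(OCc2ccccc2)c1 | starting material
3 | [3,4-bis(benzyloxy)phenyl]magnesium bromide | Br[Mg]c1ccc(OCc2ccccc2)c(OCc2ccccc2)c1 | intermediate (not isolated)
4 | bis[3,4-bis(benzyloxy)phenyl]methanol | OC(c1ccc(OCc2ccccc2)c(OCc2ccccc2)c1)c1ccc(OCc2ccccc2)c(OCc2ccccc2)c1 | intermediate
5 | bis[3,4-bis(benzyloxy)phenyl]methanone | O=C(c1ccc(OCc2ccccc2)c(OCc2ccccc2)c1)c1ccc(OCc2ccccc2)c(OCc2ccccc2)c1 | intermediate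
6 | dibenzyl succinate | O=C(CCC(=O)OCc1ccccc1)OCc1ccccc1 | starting material
7 | benzyl 2,2-bis[3,4-bis(benzyloxy)phenyl]-5-oxooxolane-3-carboxylate (racemic paraconic lactone) | O=C1CC(C(=O)OCc2ccccc2)C(c2ccc(OCc3ccccc3)c(OCc3ccccc3)c2)(c2ccc(OCc3ccccc3)c(OCc3ccccc3)c2)O1 | intermediate (not isolated)
8 | 3-(benzyloxycarbonyl)-4,4-bis[3,4-bis(benzyloxy)phenyl]but-3-enoic acid | OC(=O)CC(C(=O)OCc1ccccc1)=C(c1ccc(OCc2ccccc2)c(OCc2ccccc2)c1)c1ccc(OCc2ccccc2)c(OCc2ccccc2)c1 | intermediate
9 | (3R)-3-(benzyloxycarbonyl)-4,4-bis[3,4-bis(benzyloxy)phenyl]butanoic acid | OC(=O)C[C@@H](C(=O)OCc1ccccc1)C(c1ccc(OCc2ccccc2)c(OCc2ccccc2)c1)c1ccc(OCc2ccccc2)c(OCc2ccccc2)c1 | intermediate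
10 | 4-allyl 1-benzyl (2R)-2-{bis[3,4-bis(benzyloxy)phenyl]methyl}butanedioate | C=CCOC(=O)C[C@@H](C(=O)OCc1ccccc1)C(c1ccc(OCc2ccccc2)c(OCc2ccccc2)c1)c1ccc(OCc2ccccc2)c(OCc2ccccc2)c1 | intermediate
11 | 2,2,2-trifluoroethyl formate | O=COCC(F)(F)F | starting material
12 | lithium enolate of 10 at the allyl ester (stereocentre unchanged) | [Li]OC(OCC=C)=C[C@@H](C(=O)OCc1ccccc1)C(c1ccc(OCc2ccccc2)c(OCc2ccccc2)c1)c1ccc(OCc2ccccc2)c(OCc2ccccc2)c1 | intermediate (not isolated)
13 | 1-allyl 4-benzyl (2Z,3S)-3-{bis[3,4-bis(benzyloxy)phenyl]methyl}-2-(hydroxymethylidene)butanedioate (enol tautomer of the formyl diester) | O/C=C(\C(=O)OCC=C)[C@@H](C(=O)OCc1ccccc1)C(c1ccc(OCc2ccccc2)c(OCc2ccccc2)c1)c1ccc(OCc2ccccc2)c(OCc2ccccc2)c1 | intermediate (key-step precursor)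
14 | 3-allyl 2-benzyl (1R,2S)-6,7-bis(benzyloxy)-1-[3,4-bis(benzyloxy)phenyl]-4-hydroxy-1,2,3,4-tetrahydronaphthalene-2,3-dicarboxylate (C3 and C4 epimers) | C=CCOC(=O)C1C(O)c2cc(OCc3ccccc3)c(OCc3ccccc3)cc2[C@@H](c2ccc(OCc3ccccc3)c(OCc3ccccc3)c2)[C@@H]1C(=O)OCc1ccccc1 | intermediate (not isolated)
15 | 3-allyl 2-benzyl (1R,2S)-6,7-bis(benzyloxy)-1-[3,4-bis(benzyloxy)phenyl]-1,2-dihydronaphthalene-2,3-dicarboxylate | C=CCOC(=O)C1=Cc2cc(OCc3ccccc3)c(OCc3ccccc3)cc2[C@@H](c2ccc(OCc3ccccc3)c(OCc3ccccc3)c2)[C@@H]1C(=O)OCc1ccccc1 | intermediate (key-step product)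
16 | (1R,2S)-2-(benzyloxycarbonyl)-6,7-bis(benzyloxy)-1-[3,4-bis(benzyloxy)phenyl]-1,2-dihydronaphthalene-3-carboxylic acid | OC(=O)C1=Cc2cc(OCc3ccccc3)c(OCc3ccccc3)cc2[C@@H](c2ccc(OCc3ccccc3)c(OCc3ccccc3)c2)[C@@H]1C(=O)OCc1ccccc1 | intermediate
17 | di-tert-butyl (2S)-2-hydroxybutanedioate (di-tert-butyl L-malate) | CC(C)(C)OC(=O)C[C@H](O)C(=O)OC(C)(C)C | starting material
18 | di-tert-butyl (2S)-2-({(1R,2S)-2-(benzyloxycarbonyl)-6,7-bis(benzyloxy)-1-[3,4-bis(benzyloxy)phenyl]-1,2-dihydronaphthalen-3-yl}carbonyloxy)butanedioate | CC(C)(C)OC(=O)C[C@H](OC(=O)C1=Cc2cc(OCc3ccccc3)c(OCc3ccccc3)cc2[C@@H](c2ccc(OCc3ccccc3)c(OCc3ccccc3)c2)[C@@H]1C(=O)OCc1ccccc1)C(=O)OC(C)(C)C | intermediate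
19 | (2S)-2-({(1R,2S)-2-carboxy-6,7-dihydroxy-1-(3,4-dihydroxyphenyl)-1,2-dihydronaphthalen-3-yl}carbonyloxy)butanedioic acid | O=C(O)C[C@H](OC(=O)C1=Cc2cc(O)c(O)cc2[C@@H](c2ccc(O)c(O)c2)[C@@H]1C(=O)O)C(=O)O | target

Total step count: 10. Longest linear sequence: 10 steps (1 and 2 to 19).

Steps most likely to fail

Step 7. The C2 centre may not discriminate well enough between the two diastereotopic aryl rings. Part of the material would then close through the other ring to the 1S,2S cis diester, which cannot be corrected because epimerising its C2 leads into the mirror-image trans series. The fallback sets out from 1 and comes back at 15. It closes the ring the other way, forming C1–C8a from a planar benzylic cation at C1, so no choice between two aryl groups is needed.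
- Stobbe condensation of 1 with diallyl succinate (NaH, THF) should give (E)-3-(allyloxycarbonyl)-4-[3,4-bis(benzyloxy)phenyl]but-3-enoic acid F1.
- Its acid is joined through the pivaloyl mixed anhydride (t-BuCOCl, Et3N, LiCl) to (R)-4-benzyl-1,3-oxazolidin-2-one, giving the N-acyl oxazolidinone F2.
- Dibutylboron triflate and i-Pr2NEt, followed by a second portion of 1, should give the Evans syn-aldol adduct F3, with the future C2 fixed by the auxiliary.
- TFA ionises the benzylic alcohol, and the arylidene ring should attack the cation on the face away from the C2 acyl group, giving the trans dihydronaphthalene imide F4.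
- LiOH/H2O2 removes the auxiliary to give the C2 acid F5, and benzyl bromide with KHCO3 in DMF gives 15.

Step 4. Hydrogen may add slowly, or with poor facial selectivity, to the crowded tetrasubstituted alkene of 8. The fallback sets out from 1 (with 3 made from 2 as in step 1) and comes back at 10. It sets the centre by auxiliary-controlled enolate alkylation.
- Knoevenagel–Doebner condensation of 1 with malonic acid (pyridine, piperidine) gives (E)-3-[3,4-bis(benzyloxy)phenyl]prop-2-enoic acid F6.
- Acylation of (R)-4-benzyl-1,3-oxazolidin-2-one through the pivaloyl mixed anhydride gives the cinnamoyl imide F7.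
- Conjugate addition of Grignard reagent 3 mediated by CuBr·SMe2 gives the 3,3-diarylpropanoyl imide F8, without a new stereocentre.
- NaN(SiMe3)2 and allyl bromoacetate at −78 °C should alkylate the Z-enolate on the face away from the benzyl group of the auxiliary (Evans alkylation), giving the alkylated imide F9.
- LiOH/H2O2 gives the acid F10, and benzyl bromide with KHCO3 in DMF gives 10.

Step 6. The C3 enolate may exchange protons before it is formylated, which would erode the C2 configuration, or the formyl transfer may stop short. The fallback sets out from 10 and comes back at 15. It traps the enolate as it forms and brings in the formyl carbon under Lewis acid.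
- LiN(i-Pr)2 is added to 10 in the presence of Me3SiCl at −78 °C to give the silyl ketene acetal F11.
- Mukaiyama-type addition to trimethyl orthoformate (catalytic Me3SiOTf, CH2Cl2, −78 °C) gives the dimethyl acetal F12, a masked form of 13.
- TFA ionises the acetal to an oxocarbenium ion, the same ring closure follows, and two molecules of methanol are lost to give 15.

Further compounds
F1 | step 7 | (E)-3-(allyloxycarbonyl)-4-[3,4-bis(benzyloxy)phenyl]but-3-enoic acid | OC(=O)C/C(C(=O)OCC=C)=C\c1ccc(OCc2ccccc2)c(OCc2ccccc2)c1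
F2 | step 7 | allyl (E)-2-[3,4-bis(benzyloxy)benzylidene]-4-[(4R)-4-benzyl-2-oxo-1,3-oxazolidin-3-yl]-4-oxobutanoate | O=C(C/C(C(=O)OCC=C)=C\c1ccc(OCc2ccccc2)c(OCc2ccccc2)c1)N1[C@H](Cc2ccccc2)COC1=O
F3 | step 7 | allyl (2E,3R,4R)-2-[3,4-bis(benzyloxy)benzylidene]-3-{[(4R)-4-benzyl-2-oxo-1,3-oxazolidin-3-yl]carbonyl}-4-[3,4-bis(benzyloxy)phenyl]-4-hydroxybutanoate (syn-aldol adduct) | O=C([C@@H]([C@@H](O)c1ccc(OCc2ccccc2)c(OCc2ccccc2)c1)/C(C(=O)OCC=C)=C\c1ccc(OCc2ccccc2)c(OCc2ccccc2)c1)N1[C@H](Cc2ccccc2)COC1=O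
F4 | step 7 | allyl (1R,2S)-2-{[(4R)-4-benzyl-2-oxo-1,3-oxazolidin-3-yl]carbonyl}-6,7-bis(benzyloxy)-1-[3,4-bis(benzyloxy)phenyl]-1,2-dihydronaphthalene-3-carboxylate | C=CCOC(=O)C1=Cc2cc(OCc3ccccc3)c(OCc3ccccc3)cc2[C@@H](c2ccc(OCc3ccccc3)c(OCc3ccccc3)c2)[C@@H]1C(=O)N1[C@H](Cc2ccccc2)COC1=O
F5 | step 7 | (1R,2S)-3-(allyloxycarbonyl)-6,7-bis(benzyloxy)-1-[3,4-bis(benzyloxy)phenyl]-1,2-dihydronaphthalene-2-carboxylic acid | C=CCOC(=O)C1=Cc2cc(OCc3ccccc3)c(OCc3ccccc3)cc2[C@@H](c2ccc(OCc3ccccc3)c(OCc3ccccc3)c2)[C@@H]1C(=O)O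
F6 | step 4 | (E)-3-[3,4-bis(benzyloxy)phenyl]prop-2-enoic acid | OC(=O)/C=C/c1ccc(OCc2ccccc2)c(OCc2ccccc2)c1
F7 | step 4 | (4R)-4-benzyl-3-{(E)-3-[3,4-bis(benzyloxy)phenyl]prop-2-enoyl}-1,3-oxazolidin-2-one | O=C(/C=C/c1ccc(OCc2ccccc2)c(OCc2ccccc2)c1)N1[C@H](Cc2ccccc2)COC1=O
F8 | step 4 | (4R)-4-benzyl-3-{3,3-bis[3,4-bis(benzyloxy)phenyl]propanoyl}-1,3-oxazolidin-2-one | O=C(CC(c1ccc(OCc2ccccc2)c(OCc2ccccc2)c1)c1ccc(OCc2ccccc2)c(OCc2ccccc2)c1)N1[C@H](Cc2ccccc2)COC1=O
F9 | step 4 | allyl (3R)-3-{[(4R)-4-benzyl-2-oxo-1,3-oxazolidin-3-yl]carbonyl}-4,4-bis[3,4-bis(benzyloxy)phenyl]butanoate | C=CCOC(=O)C[C@@H](C(=O)N1[C@H](Cc2ccccc2)COC1=O)C(c1ccc(OCc2ccccc2)c(OCc2ccccc2)c1)c1ccc(OCc2ccccc2)c(OCc2ccccc2)c1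
F10 | step 4 | (2R)-4-(allyloxy)-2-{bis[3,4-bis(benzyloxy)phenyl]methyl}-4-oxobutanoic acid | C=CCOC(=O)C[C@@H](C(=O)O)C(c1ccc(OCc2ccccc2)c(OCc2ccccc2)c1)c1ccc(OCc2ccccc2)c(OCc2ccccc2)c1
F11 | step 6 | benzyl (2S)-4-(allyloxy)-2-{bis[3,4-bis(benzyloxy)phenyl]methyl}-4-(trimethylsilyloxy)but-3-enoate (silyl ketene acetal of 10) | C=CCOC(O[Si](C)(C)C)=C[C@@H](C(=O)OCc1ccccc1)C(c1ccc(OCc2ccccc2)c(OCc2ccccc2)c1)c1ccc(OCc2ccccc2)c(OCc2ccccc2)c1
F12 | step 6 | 1-allyl 4-benzyl (3S)-3-{bis[3,4-bis(benzyloxy)phenyl]methyl}-2-(dimethoxymethyl)butanedioate (C2 epimers) | C=CCOC(=O)C(C(OC)OC)[C@@H](C(=O)OCc1ccccc1)C(c1ccc(OCc2ccccc2)c(OCc2ccccc2)c1)c1ccc(OCc2ccccc2)c(OCc2ccccc2)c1
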